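The runs are simulated from invented constants, noise included.

The amounts in the earlier runs are where I start, so I set them beside the new flasks and the questions.

| flask | substrate | partner | remark | time |
|---|---|---|---|---|
| Thursday's | 0.070 M | 1.5 equiv | run made earlier |  |
| Monday's | 0.11 M | 1.5 equiv | run made earlier |  |
| Sunday's | 0.050 M | 0.75 equiv | run made earlier |  |
| west | 0.050 M | 1.50 equiv |  | 25 min |
| south-east | 0.050 M | 1.50 equiv |  | 3.0 min |
| east | 0.050 M | 1.50 equiv |  | 10 min |

| run | time / min | substrate / % | double product / % | single product / % |
|---|---|---|---|---|
| Thursday's | 0.833 | 6.9 | 21.9 | 24.7 |
| Thursday's | 2.00 | 2.1 | 37.8 | 13.2 |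
| Thursday's | 2.50 | 0.5 | 41.3 | 9.8 |
| Thursday's | 4.00 | 0.9 | 47.4 | 4.8 |
| Monday's | 0.417 | 10.2 | 17.2 | 26.8 |
| Monday's | 1.33 | 2.0 | 38.2 | 12.4 |
| Monday's | 2.50 | 0 | 47.3 | 4.8 |
| Monday's | 4.00 | 0 | 51.0 | 1.8 |
| Sunday's | 0.417 | 30.5 | 2.3 | 16.9 |
| Sunday's | 1.33 | 9.7 | 9.2 | 22.3 |
| Sunday's | 2.50 | 3.9 | 13.5 | 18.7 |
| Sunday's | 4.00 | 2.6 | 18.4 | 15.2 |

(readings scatter by 0.5 percentage points)

- which of these there is most of at the end, counted by the substrate in it, west (substrate / double product / single product)
- which of these there is most of at the end, counted by the substrate in it, south-east (substrate / double product / single product)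
- which of these there is most of at the end, counted by the substrate in it, east (substrate / double product / single product)
- the largest of these amounts at the end, in percent of the substrate charged, west
- the largest of these amounts at the end, in percent of the substrate charged, south-east
- the largest of these amounts at the end, in percent of the substrate charged, east

- the analysis behind the earlier runs scatters by 0.5 percentage points, standard deviation

My bench rule is that at equal equivalents a dilute flask passes through the same amounts as a strong one, only later. So I multiply substrate concentration by time, and that product, 9.00 M·s for south-east, is what I call the dose. I test the rule first. Thursday's run at 2.00 min has a dose of 8.40 M·s and Monday's at 1.33 min has 8.78 M·s, and they read 37.8% and 38.2% double product, a gap within the scatter of 0.5 percentage points. South-east sits just past them, so I commit to about 38.2% double product there, with about 12.4% single product.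

Monday's last reading, at a dose of 26.4 M·s, gives 51.0% double product and 1.8% single product, which sum to 52.8% with no substrate read. I take that sum, a reading with its scatter, as my estimate of where double product ends at these equivalents. East has a dose of 30.0 M·s, a little beyond Monday's, so I expect slightly over 51.0% there. West has 75.0 M·s, which is 2.84 times Monday's, so I expect about that sum.

The border appears in the ratio of equivalents. Sunday's run has 0.500 of Thursday's equivalents. At 4.00 min its dose of 12.0 M·s exceeds Thursday's 10.5 M·s at 2.50 min, yet it reads 18.4% double product against 41.3%. So the dose does not carry over from Thursday's equivalents to Sunday's, and I use it for the new flasks because, at 1.50 equiv, they have the equivalents of Thursday's and Monday's runs.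

The forecast names double product for west, double product for south-east and double product for east, with 52.6%, 38.7% and 51.4%, on the ground that “the 0.050 M runs should follow the same curve”.

The flasks give double product at 52.1% in west, double product at 38.7% in south-east and double product at 51.1% in east, so south-east, at its dose of 9.00 M·s, stands 0.50 points above my figure.

    2 substrate → self-condensation product (k = 0.610 L mol⁻¹ s⁻¹)
    single product → over-reaction product (k = 3.30 × 10⁻⁶ s⁻¹)
    partner + single product → double product + released group (k = 0.250 L mol⁻¹ s⁻¹)
    substrate + partner → single product + released group (k = 0.430 L mol⁻¹ s⁻¹)

South-east starts with the making of single product using substrate at 0.53 times the rate of self-condensation. By 0.236 min that ratio has drifted to 1.1, and at 3.00 min self-condensation product holds 47.9% of the substrate charged. The south-east flask left until 50 s has a dose of 2.50 M·s, less than the 2.75 M·s of Monday's first reading, and it holds 15.6% double product against the 17.2% read there.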